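## The problem

The target is a flavone (2-aryl-4H-chromen-4-one) with no stereocentre, so the whole difficulty lies in its substitution pattern. Ring A carries no hydrogen: C5, C6, C7 and C8 bear methoxy groups and C4a and C8a are the fusion carbons. It must therefore enter as a pentaoxygenated benzene with a single carbon substituent, and every reaction at that substituent is flanked by two ortho groups. Ring B is a syringyl unit whose 4'-hydroxyl must end free beside six methyl ethers, so it needs a protecting group that leaves without touching an aryl methyl ether. The C5 methoxy group lies peri to the C4 carbonyl and is cleaved by Lewis acids or by prolonged heating with strong protic acid. The tetra- and pentaoxygenated rings are also readily oxidised to quinones, so harsh acid and strong oxidants are excluded late in the route. The classical chalcone and Baker–Venkataraman routes require enolate chemistry at an aryl ketone on this crowded ring A. The enabling feature is that C2, C3 and C4 of ring C form a three-carbon unit oxygenated at both ends (O1 on C2, the carbonyl oxygen on C4) and flanked by the two aryl rings. A 3,5-diarylisoxazole can carry this unit in masked form, with C2 and ring B coming from an aryl nitrile oxide and C3 and C4 from a terminal alkyne on ring A.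

## Retrosynthesis

**Ring C closure and unmasking (17 from 15).** The O1–C2 bond is cut, both phenols are returned to methoxymethyl ethers and C2 carries an amino group in place of O1. This gives the open-chain enaminoketone 15, which passes through the free bisphenol 16 on the way forward. Cutting C2–C3 or C3–C4 instead would require a late C–C bond next to the crowded ring A; cutting C–O asks only for a phenol and an electrophilic C2. One acid treatment should remove both acetals and close the ring with loss of ammonia. It must be mild enough to spare the C5 methyl ether.

**Enaminoketone to isoxazole (15 from 14).** The amino nitrogen and the ketone oxygen are reconnected as an N–O bond, turning the vinylogous amide into the aromatic isoxazole 14. This replaces a 1,3-diketone, which would have to be made by acylating an enolate beside ring A, with a heterocycle that is inert to base and nucleophiles. The forward step must be a two-electron reduction of the N–O bond that leaves aryl ethers and acetals alone.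

**Isoxazole to alkyne and nitrile oxide (14 from 8 and 13).** The isoxazole C3–C4 and O1–C5 bonds are cut, corresponding to flavone C2–C3 and C4–O. This divides the molecule into two monocyclic benzenes of similar size, alkyne 8 and nitrile oxide 13. Building the isoxazole by condensing hydroxylamine with a diketone or ynone would need the very dicarbonyl compound the plan avoids and would leave the regiochemistry open. The forward cycloaddition must give the 3,5-isomer and must outrun dimerisation of the dipole.

**Nitrile oxide back to syringaldehyde (13 from 12, 11, 10, 9).** Only functional-group changes are involved. The nitrile oxide 13 comes from hydroximoyl chloride 12, this from aldoxime 11, the oxime from aldehyde 10, and 10 from syringaldehyde 9 by protection. The methoxymethyl group is chosen for the 4-hydroxyl because the same acid that unmasks ring A will remove it, which saves a separate deprotection on the finished flavone.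

**Alkyne to protected phenol (8 from 7, then 7 from 5 via 6).** The terminal alkyne carbon is removed by a one-carbon homologation of aldehyde 7. The aryl–CHO bond (future C4a–C4) is then cut by directed metalation of 5 through aryllithium 6. A cross-coupling of an ethynyl group onto a hexasubstituted, electron-rich aryl halide would be slow. The aldehyde route instead uses the methoxymethyl ether as ortho director at the only remaining C–H.

**Protected phenol to tetramethoxybenzene (5 from 4, then 4 from 1 via 2 and 3).** The acetal is removed to phenol 4, and the C–O bond at the future C8a is cut back to 1,2,3,4-tetramethoxybenzene 1. The two free positions of 1 are equivalent, so lithiation to 2, borylation to 3 and oxidation place the oxygen without a regiochemical question. This is one operation shorter than formylation followed by oxidative rearrangement.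

## Roads not taken

**Alternative 1: dehydrogenative enol O–aryl closure onto ring A.**
- Cut: O1–C8a, made last. The diketone A2 would come from a Claisen condensation of acetophenone A3 (one Friedel–Crafts acetylation of 1) with a tosyl-protected syringate ester.
- Key step: one-electron oxidation of the tetramethoxyaryl ring of A2. The enol oxygen attacks the single aryl C–H, and rearomatisation gives the tosyl flavone A1. Detosylation would follow.
- Merits: it is clearly the shortest road, about five steps against nine. It needs no phenol and no protecting group on ring A, and the lone C–H leaves no doubt about where the oxygen must go.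
- Weak points:
  - The enolised diketone is itself easily oxidised at its central carbon.
  - Every methoxy-bearing carbon of the radical cation is open to ipso attack with loss of methanol toward quinones.
  - Ring B has to be deactivated as a tosylate, whose later basic removal endangers the base-sensitive pyranone.
  - A six-membered C–O closure of this kind onto a position ortho to an acyl group would first have to be developed.
- Comparison: Alternative 1 wins on step count. The chosen plan sets against this that every step is an established reaction on an established substrate class, and that no oxidant ever meets the electron-rich ring A.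

**Alternative 2: symmetric tetramethoxybenzyne insertion into an arylpropiolic acid.**
- Cut: C8a–O1 and C4a–C4 together.
- Key step: fluoride releases benzyne A6 from silyl triflate A5. The carboxylate of acid A7 adds to it, and the resulting ortho aryl anion attacks the acyl carbon, giving the o-hydroxyaryl ynone A4. A 6-endo closure and hydrogenolysis (H2, Pd/C) would finish.
- Merits: the final assembly is highly convergent. The aryne is symmetric, so the sense of addition is irrelevant. A4 is a proven flavone precursor.
- Weak points:
  - A5 is a hexasubstituted benzene that would take about four steps from phenol 4, no shorter than alkyne 8.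
  - Acyl transfer through a four-membered transition state competes with simple protonation of the aryl anion, which ends in the aryl ester.
  - A7 can decarboxylate or present its alkyne to the aryne.
  - The closure of A4 needs control of 6-endo against 5-exo attack.
- Comparison: the length is similar and the convergence is at least as good. The chemoselectivity of the key step is less secure than that of a nitrile oxide cycloaddition to a terminal alkyne. The chosen plan keeps an ynone only as a fallback, made by unambiguous acetylide addition.

**Alternative 3: squarate-to-hydroquinone ring expansion builds ring A.**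
- Cut: ring A is constructed, with C8–C8a formed last. The organolithium from bromopyranone A11 adds to dimethyl squarate A10 to give the 4-hydroxycyclobutenone A9.
- Key step: thermolysis opens A9 to a dienylketene. Its ketene carbon closes onto the pyranone CH next to the ring oxygen in a six-electron electrocyclisation, and tautomerisation gives the 5,8-hydroquinone A8. Double O-methylation and hydrogenolysis would follow.
- Merits: the placement of all six ring A substituents is fixed by connectivity. Two methoxy groups arrive with A10. It is the only road independent of 1, and it would serve analogues that differ at C5 and C8 better than the chosen plan.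
- Weak points:
  - A11 must be made in several steps and metalated without adding to its own enone.
  - A8 is prone to air oxidation to the 5,8-quinone.
  - Methylating the chelated C5 hydroxyl needs forcing conditions.
  - The sequence is the longest of the four, and it rebuilds a benzene ring that can be bought with its four methoxy groups in place.
- Comparison: for this target the chosen plan is shorter and avoids oxidation-prone intermediates.

Key step: step 7

## Route

Assumption: aldoxime 11 is drawn as its E isomer, hydroximoyl chloride 12 as Z and enaminoketone 15 as the hydrogen-bonded Z isomer; none of these geometries is carried into the target, which has no stereocentre.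

Step 1
Reactants: 1 1,2,3,4-tetramethoxybenzene
Product: 4 2,3,4,5-tetramethoxyphenol, via aryllithium 2 (not isolated), via aryl boronate 3 (not isolated)
Conditions: n-BuLi, TMEDA, THF, 0 °C; B(OMe)3, −78 °C to rt; AcOH, 30% aq H2O2, 0 °C to rt
Reagents that add atoms: hydrogen peroxide, OO
Why: Directed ortho-metalation of an aryl methyl ether (the two free positions of 1 are equivalent), borylation and oxidative boron-to-oxygen aryl migration should give the phenol in one flask; the acidic peroxide stage protects the electron-rich phenol from base-promoted oxidation.

Step 2
Reactants: 4 2,3,4,5-tetramethoxyphenol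
Product: 5 1,2,3,4-tetramethoxy-5-(methoxymethoxy)benzene
Conditions: NaH, MOMCl, THF, 0 °C to rt
Reagents that add atoms: chloromethyl methyl ether, COCCl
Why: Williamson-type O-alkylation of the sodium phenoxide; the acetal is chosen as a strong ortho-directing group that later leaves under mild acid.

Step 3
Reactants: 5 1,2,3,4-tetramethoxy-5-(methoxymethoxy)benzene
Product: 7 2,3,4,5-tetramethoxy-6-(methoxymethoxy)benzaldehyde, via aryllithium 6 (not isolated)
Conditions: n-BuLi, TMEDA, THF, −20 to 0 °C; DMF, 0 °C to rt; H2O
Reagents that add atoms: N,N-dimethylformamide, CN(C)C=O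
Why: Directed ortho-metalation at the only aromatic C–H, which is flanked by the methoxymethoxy and a methoxy group, followed by formylation of the aryllithium with DMF; no regiochemical alternative exists.

Step 4
Reactants: 7 2,3,4,5-tetramethoxy-6-(methoxymethoxy)benzaldehyde
Product: 8 1-ethynyl-2,3,4,5-tetramethoxy-6-(methoxymethoxy)benzene
Conditions: dimethyl (1-diazo-2-oxopropyl)phosphonate, K2CO3, MeOH, rt
Reagents that add atoms: dimethyl (1-diazo-2-oxopropyl)phosphonate, COP(=O)(OC)C(=[N+]=[N-])C(C)=O
Why: Seyferth–Gilbert homologation in its Ohira–Bestmann form converts the non-enolisable aldehyde into the terminal alkyne under mild basic conditions that leave the acetal and the methyl ethers untouched.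

Step 5
Reactants: 9 syringaldehyde (4-hydroxy-3,5-dimethoxybenzaldehyde)
Product: 10 3,5-dimethoxy-4-(methoxymethoxy)benzaldehyde
Conditions: MOMCl, i-Pr2NEt, CH2Cl2, 0 °C to rt
Reagents that add atoms: chloromethyl methyl ether, COCCl
Why: O-alkylation of the acidic para-formyl phenol with an amine base; the same acetal as on ring A is used so that one acid step later frees both phenols.

Step 6
Reactants: 10 3,5-dimethoxy-4-(methoxymethoxy)benzaldehyde
Product: 11 (E)-3,5-dimethoxy-4-(methoxymethoxy)benzaldehyde oxime
Conditions: NH2OH·HCl, NaOAc, EtOH/H2O, rt
Reagents that add atoms: hydroxylamine hydrochloride, Cl.NO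
Why: Condensation of the aldehyde with hydroxylamine under acetate buffer, which is too weakly acidic to cleave the aryl acetal, should give the aldoxime.

Step 7
Reactants: 8 1-ethynyl-2,3,4,5-tetramethoxy-6-(methoxymethoxy)benzene; 11 (E)-3,5-dimethoxy-4-(methoxymethoxy)benzaldehyde oxime
Product: 14 3-[3,5-dimethoxy-4-(methoxymethoxy)phenyl]-5-[2,3,4,5-tetramethoxy-6-(methoxymethoxy)phenyl]isoxazole, via hydroximoyl chloride 12 (not isolated), via nitrile oxide 13 (not isolated)
Conditions: NCS, DMF, rt; then 8, Et3N (slow addition), rt to 40 °C
Reagents that add atoms: none
Why: N-Chlorosuccinimide chlorinates the aldoxime carbon of 11 to give hydroximoyl chloride 12, and slowly added triethylamine removes HCl to release nitrile oxide 13 at a low stationary concentration. 13 then adds to the terminal alkyne of 8 in a concerted, asynchronous thermal [3+2] cycloaddition (Huisgen 1,3-dipolar cycloaddition); the closest known reaction type is the synthesis of 3,5-diarylisoxazoles from aryl nitrile oxides and arylacetylenes. The isoxazole ring closes in this single intermolecular cycloaddition, in which the nitrile oxide carbon bonds to the terminal alkyne carbon (future C2–C3) and the oxygen to the aryl-bearing carbon (future C4–O), so the aromatic heterocycle forms without a separate cyclisation or oxidation. No stereocentre is created. The step needs regioselectivity for the 3,5- over the 3,4-disubstituted isomer and must outrun dimerisation of 13 to the furoxan. The terminal alkyne secures the first: its unsubstituted carbon is the less hindered terminus and carries the frontier-orbital coefficient that pairs with the nitrile oxide carbon, and the two ortho substituents of ring A shield the internal carbon further. Slow base addition and an excess of the cheaper oxime component should secure the second. Triethylamine in DMF near room temperature leaves both acetals and all methyl ethers intact.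

Step 8
Reactants: 14 3-[3,5-dimethoxy-4-(methoxymethoxy)phenyl]-5-[2,3,4,5-tetramethoxy-6-(methoxymethoxy)phenyl]isoxazole
Product: 15 (Z)-3-amino-3-[3,5-dimethoxy-4-(methoxymethoxy)phenyl]-1-[2,3,4,5-tetramethoxy-6-(methoxymethoxy)phenyl]prop-2-en-1-one
Conditions: Mo(CO)6, MeCN/H2O, reflux
Reagents that add atoms: none
Why: Reductive N–O cleavage of an isoxazole by zerovalent molybdenum: coordination at nitrogen, insertion into the weak N–O bond and hydrolysis by water should give the hydrogen-bonded Z enaminoketone under neutral conditions that spare acetals and aryl ethers.

Step 9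
Reactants: 15 (Z)-3-amino-3-[3,5-dimethoxy-4-(methoxymethoxy)phenyl]-1-[2,3,4,5-tetramethoxy-6-(methoxymethoxy)phenyl]prop-2-en-1-one
Product: 17 4'-hydroxy-3',5,5',6,7,8-hexamethoxyflavone, via bisphenol enaminoketone 16 (not isolated)
Conditions: HCl (about 1.5 M) in MeOH, 45–50 °C
Reagents that add atoms: none
Why: Acid-catalysed acetal exchange removes both methoxymethyl groups, and the freed ring A phenol of 16 adds to the protonated enaminone at C2 (6-endo-trig conjugate addition) and expels ammonia as its hydrochloride, which aromatises the pyranone ring; the acid is kept dilute and the temperature moderate to spare the C5 methyl ether.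

## Compound list

1 | 1,2,3,4-tetramethoxybenzene | COc1ccc(OC)c(OC)c1OC | starting material
2 | (2,3,4,5-tetramethoxyphenyl)lithium | [Li]c1cc(OC)c(OC)c(OC)c1OC | intermediate
3 | dimethyl (2,3,4,5-tetramethoxyphenyl)boronate (present as its lithium methoxide adduct) | COB(OC)c1cc(OC)c(OC)c(OC)c1OC | intermediate
4 | 2,3,4,5-tetramethoxyphenol | COc1cc(O)c(OC)c(OC)c1OC | intermediate
5 | 1,2,3,4-tetramethoxy-5-(methoxymethoxy)benzene | COCOc1cc(OC)c(OC)c(OC)c1OC | intermediate
6 | [2,3,4,5-tetramethoxy-6-(methoxymethoxy)phenyl]lithium | [Li]c1c(OCOC)c(OC)c(OC)c(OC)c1OC | intermediate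
7 | 2,3,4,5-tetramethoxy-6-(methoxymethoxy)benzaldehyde | COCOc1c(C=O)c(OC)c(OC)c(OC)c1OC | intermediate
8 | 1-ethynyl-2,3,4,5-tetramethoxy-6-(methoxymethoxy)benzene | C#Cc1c(OCOC)c(OC)c(OC)c(OC)c1OC | intermediate
9 | syringaldehyde (4-hydroxy-3,5-dimethoxybenzaldehyde) | COc1cc(C=O)cc(OC)c1O | starting material
10 | 3,5-dimethoxy-4-(methoxymethoxy)benzaldehyde | COCOc1c(OC)cc(C=O)cc1OC | intermediate
11 | (E)-3,5-dimethoxy-4-(methoxymethoxy)benzaldehyde oxime | COCOc1c(OC)cc(/C=N/O)cc1OC | intermediate
12 | (Z)-N-hydroxy-3,5-dimethoxy-4-(methoxymethoxy)benzenecarboximidoyl chloride | COCOc1c(OC)cc(/C(Cl)=N/O)cc1OC | intermediate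
13 | 3,5-dimethoxy-4-(methoxymethoxy)benzonitrile oxide | COCOc1c(OC)cc(C#[N+][O-])cc1OC | intermediate
14 | 3-[3,5-dimethoxy-4-(methoxymethoxy)phenyl]-5-[2,3,4,5-tetramethoxy-6-(methoxymethoxy)phenyl]isoxazole | COCOc1c(OC)c(OC)c(OC)c(OC)c1-c1cc(-c2cc(OC)c(OCOC)c(OC)c2)no1 | intermediate
15 | (Z)-3-amino-3-[3,5-dimethoxy-4-(methoxymethoxy)phenyl]-1-[2,3,4,5-tetramethoxy-6-(methoxymethoxy)phenyl]prop-2-en-1-one | COCOc1c(OC)c(OC)c(OC)c(OC)c1C(=O)/C=C(\N)c1cc(OC)c(OCOC)c(OC)c1 | intermediate
16 | (Z)-3-amino-3-(4-hydroxy-3,5-dimethoxyphenyl)-1-(2-hydroxy-3,4,5,6-tetramethoxyphenyl)prop-2-en-1-one | COc1cc(/C(N)=C/C(=O)c2c(O)c(OC)c(OC)c(OC)c2OC)cc(OC)c1O | intermediate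
17 | 4'-hydroxy-3',5,5',6,7,8-hexamethoxyflavone [2-(4-hydroxy-3,5-dimethoxyphenyl)-5,6,7,8-tetramethoxy-4H-chromen-4-one] | COc1cc(-c2cc(=O)c3c(OC)c(OC)c(OC)c(OC)c3o2)cc(OC)c1O | target

## Step count and risk assessment

Total step count: 9. Longest linear sequence: 7 steps (steps 1, 2, 3, 4, 7, 8 and 9, from 1); the ring B branch contributes steps 5 and 6 before the convergent step 7.

**Step 7 (key step).** The most likely failure is dimerisation of the nitrile oxide to the furoxan outrunning cycloaddition, because the alkyne is electron-rich and flanked by two ortho substituents. Ring chlorination of the electron-rich oxime during the chlorination stage is a lesser risk. The fallback abandons the dipole and sets out from aldehydes 10 and 7. The homologation of step 4 applied to 10 would give 5-ethynyl-1,3-dimethoxy-2-(methoxymethoxy)benzene F1. Its lithium acetylide (n-BuLi, THF, −78 °C) would add to 7 to give racemic 3-[3,5-dimethoxy-4-(methoxymethoxy)phenyl]-1-[2,3,4,5-tetramethoxy-6-(methoxymethoxy)phenyl]prop-2-yn-1-ol F2. Oxidation with MnO2 in CH2Cl2 would give 3-[3,5-dimethoxy-4-(methoxymethoxy)phenyl]-1-[2,3,4,5-tetramethoxy-6-(methoxymethoxy)phenyl]prop-2-yn-1-one F3. Conjugate addition of ammonia in methanol would then place the nitrogen on the ring B carbon and return to the route at enaminoketone 15.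

**Step 9.** The risk is acid-promoted loss of the C5 methyl ether, which is assisted by chelation to the C4 carbonyl once the flavone has formed, if the hindered ring A acetal is slow to leave and heating has to be prolonged. The fallback reverses the order of unmasking and starts from isoxazole 14. Methanolic HCl at room temperature, with no carbonyl yet present to activate the neighbouring methoxy group, would give 2-[3-(4-hydroxy-3,5-dimethoxyphenyl)isoxazol-5-yl]-3,4,5,6-tetramethoxyphenol F4. Cleavage of its N–O bond with Mo(CO)6 in wet acetonitrile would return to the route at bisphenol enaminoketone 16, which should close to 17 on warming with acetic acid.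

**Step 4.** The risk is slow addition of the diazophosphonate anion to a hindered and very electron-rich aldehyde, so that methanolysis of the reagent consumes it before conversion is complete. The fallback is a Corey–Fuchs sequence from 7. CBr4 and PPh3 with Et3N in CH2Cl2 would give 1-(2,2-dibromoethenyl)-2,3,4,5-tetramethoxy-6-(methoxymethoxy)benzene F5. n-BuLi in THF at −78 °C followed by water would then return to the route at alkyne 8.

**Step 1.** The risk is oxidative degradation of the electron-rich phenol toward a quinone during the peroxide stage, or incomplete metalation. The fallback introduces the oxygen by formylation and oxidative rearrangement, starting from 1. Rieche formylation (Cl2CHOMe, TiCl4, CH2Cl2, 0 °C) would give 2,3,4,5-tetramethoxybenzaldehyde F6. Baeyer–Villiger oxidation with mCPBA would give 2,3,4,5-tetramethoxyphenyl formate F7. Methanolysis with K2CO3 would return to the route at phenol 4.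

## Further compounds

F1 | step 7 | 5-ethynyl-1,3-dimethoxy-2-(methoxymethoxy)benzene | C#Cc1cc(OC)c(OCOC)c(OC)c1
F2 | step 7 | racemic 3-[3,5-dimethoxy-4-(methoxymethoxy)phenyl]-1-[2,3,4,5-tetramethoxy-6-(methoxymethoxy)phenyl]prop-2-yn-1-ol | COCOc1c(OC)c(OC)c(OC)c(OC)c1C(O)C#Cc1cc(OC)c(OCOC)c(OC)c1
F3 | step 7 | 3-[3,5-dimethoxy-4-(methoxymethoxy)phenyl]-1-[2,3,4,5-tetramethoxy-6-(methoxymethoxy)phenyl]prop-2-yn-1-one | COCOc1c(OC)c(OC)c(OC)c(OC)c1C(=O)C#Cc1cc(OC)c(OCOC)c(OC)c1
F4 | step 9 | 2-[3-(4-hydroxy-3,5-dimethoxyphenyl)isoxazol-5-yl]-3,4,5,6-tetramethoxyphenol | COc1cc(-c2cc(-c3c(O)c(OC)c(OC)c(OC)c3OC)on2)cc(OC)c1O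
F5 | step 4 | 1-(2,2-dibromoethenyl)-2,3,4,5-tetramethoxy-6-(methoxymethoxy)benzene | COCOc1c(C=C(Br)Br)c(OC)c(OC)c(OC)c1OC
F6 | step 1 | 2,3,4,5-tetramethoxybenzaldehyde | COc1cc(C=O)c(OC)c(OC)c1OC
F7 | step 1 | 2,3,4,5-tetramethoxyphenyl formate | COc1cc(OC=O)c(OC)c(OC)c1OC
A1 | alternative 1 | 4'-O-tosyl-3',5,5',6,7,8-hexamethoxyflavone | COc1cc(-c2cc(=O)c3c(OC)c(OC)c(OC)c(OC)c3o2)cc(OC)c1OS(=O)(=O)c1ccc(C)cc1
A2 | alternative 1 | 1-(2,3,4,5-tetramethoxyphenyl)-3-[3,5-dimethoxy-4-(tosyloxy)phenyl]propane-1,3-dione | COc1cc(C(=O)CC(=O)c2cc(OC)c(OC)c(OC)c2OC)cc(OC)c1OS(=O)(=O)c1ccc(C)cc1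
A3 | alternative 1 | 1-(2,3,4,5-tetramethoxyphenyl)ethan-1-one | CC(=O)c1cc(OC)c(OC)c(OC)c1OC
A4 | alternative 2 | 1-(2-hydroxy-3,4,5,6-tetramethoxyphenyl)-3-[4-(benzyloxy)-3,5-dimethoxyphenyl]prop-2-yn-1-one | COc1cc(C#CC(=O)c2c(O)c(OC)c(OC)c(OC)c2OC)cc(OC)c1OCc1ccccc1
A5 | alternative 2 | 2,3,4,5-tetramethoxy-6-(trimethylsilyl)phenyl trifluoromethanesulfonate | COc1c(OC)c(OC)c(OS(=O)(=O)C(F)(F)F)c([Si](C)(C)C)c1OC
A6 | alternative 2 | 3,4,5,6-tetramethoxybenzyne | COC1=C(OC)C(OC)=C(OC)C#C1
A7 | alternative 2 | 3-[4-(benzyloxy)-3,5-dimethoxyphenyl]prop-2-ynoic acid | COc1cc(C#CC(=O)O)cc(OC)c1OCc1ccccc1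
A8 | alternative 3 | 4'-O-benzyl-5,8-dihydroxy-3',5',6,7-tetramethoxyflavone | COc1cc(-c2cc(=O)c3c(O)c(OC)c(OC)c(O)c3o2)cc(OC)c1OCc1ccccc1
A9 | alternative 3 | racemic 4-{6-[4-(benzyloxy)-3,5-dimethoxyphenyl]-4-oxo-4H-pyran-3-yl}-4-hydroxy-2,3-dimethoxycyclobut-2-en-1-one | COC1=C(OC)C(O)(c2coc(-c3cc(OC)c(OCc4ccccc4)c(OC)c3)cc2=O)C1=O
A10 | alternative 3 | dimethyl squarate (3,4-dimethoxycyclobut-3-ene-1,2-dione) | COC1=C(OC)C(=O)C1=O
A11 | alternative 3 | 2-[4-(benzyloxy)-3,5-dimethoxyphenyl]-5-bromo-4H-pyran-4-one | COc1cc(-c2cc(=O)c(Br)co2)cc(OC)c1OCc1ccccc1
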